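**Retrosynthetic overview**
- The target is reached from its octa-O-methyl ether by cleaving all eight aryl methyl ethers in the last step.
- Both pyranone rings (rings C) are disconnected at C4–C4a by a twofold intramolecular Friedel–Crafts acylation, leading back to a bis(3-aryloxy-2-arylacrylic acid) built on a hexamethoxybiphenyl.
- The strategy rests on one feature: in each ring A, C4a is the only carbon that carries hydrogen, and it lies ortho to the aryl ether oxygen O1 on C8a (C5, C6 and C7 carry oxygen, C8 carries the biaryl bond), so the acyl carbon has a single site to attack.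
- The two O1–C2 bonds come from twofold vinylic substitution of ethyl 3-chloro-2-(4-methoxyphenyl)acrylate by the biphenyl-2,2'-diol; the C8–C8' bond comes from oxidative dimerization of 3,4,5-trimethoxyphenol.
- Ring order: rings A and B are bought, the C8–C8' axis is made first, and the two rings C are closed last in one operation.

Key step: step 6

Remark: the target has no stereocenter and its SMILES assigns no sense to the tetra-ortho-substituted 8,8' axis, so the axis is left uncontrolled and the material is expected as the racemate.

**Step 1**
Reactants: 1 3,4,5-trimethoxyphenol; 1 3,4,5-trimethoxyphenol (second molecule)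
Product: 2 4,4',5,5',6,6'-hexamethoxybiphenyl-2,2'-diol
Conditions: FeCl3 (10 mol %), t-BuOOt-Bu (0.6 equiv per phenol), (CF3)2CHOH, rt, stopped before full conversion
Reagents that add atoms: 3,4,5-trimethoxyphenol (the second molecule of 1, which becomes the other half of the biphenyl), COc1cc(O)cc(OC)c1OC
Why: Oxidative dehydrodimerization of a phenol through its phenoxyl radical: two molecules of 1 are joined, the para position of 1 carries OMe and the two ortho carbons are equivalent, so ortho–ortho C–C coupling and tautomerization give the 2,2'-biphenol, while the anhydrous fluoroalcohol disfavours oxidative demethylation to the para-quinone.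

**Step 2**
Reactants: 3 ethyl 4-methoxyphenylacetate; 4 ethyl formate
Product: 5 ethyl 2-(4-methoxyphenyl)-3-oxopropanoate (obtained largely as its enol, ethyl 3-hydroxy-2-(4-methoxyphenyl)acrylate; the α-carbon is stereochemically labile)
Conditions: NaH, THF, 0 °C to rt; then aq. HCl
Reagents that add atoms: none
Why: Crossed Claisen condensation (C-formylation): ethyl formate has no α-hydrogen and is the more electrophilic ester, and the product is withdrawn from the equilibrium as its stabilized sodium enolate.

**Step 3**
Reactants: 5 ethyl 2-(4-methoxyphenyl)-3-oxopropanoate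
Product: 6 ethyl (E)-3-chloro-2-(4-methoxyphenyl)acrylate (Cl trans to the ester; any Z isomer formed alongside is carried on)
Conditions: (COCl)2, DMF (cat.), CH2Cl2, 0 °C to rt
Reagents that add atoms: oxalyl chloride, ClC(=O)C(=O)Cl
Why: Vilsmeier-type deoxychlorination of a vinylogous acid: the chloroiminium salt activates the enol oxygen, chloride adds to the former formyl carbon and DMF is expelled, as in the conversion of enolized 1,3-dicarbonyl compounds into β-chloro enones and enoates; either alkene isomer is usable because step 4 is stereoconvergent.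

**Step 4**
Reactants: 2 4,4',5,5',6,6'-hexamethoxybiphenyl-2,2'-diol; 6 ethyl (E)-3-chloro-2-(4-methoxyphenyl)acrylate; 6 ethyl (E)-3-chloro-2-(4-methoxyphenyl)acrylate (second molecule)
Product: 7 diethyl (2E,2'E)-3,3'-[(4,4',5,5',6,6'-hexamethoxybiphenyl-2,2'-diyl)bis(oxy)]bis[2-(4-methoxyphenyl)acrylate] (each aryloxy group trans to CO2Et and cis to the 4-methoxyphenyl group)
Conditions: 6 (2.3 equiv), Cs2CO3 (3 equiv), DMF (degassed), 60 °C, N2
Reagents that add atoms: ethyl (E)-3-chloro-2-(4-methoxyphenyl)acrylate (the second molecule of 6, taken up by the second hydroxyl group), CCOC(=O)/C(=C/Cl)c1ccc(OC)cc1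
Why: Twofold nucleophilic vinylic substitution by addition–elimination: each of the two caesium phenoxide oxygens of 2 adds to the chlorine-bearing carbon of one molecule of 6 to give an ester- and aryl-stabilized carbanion that can rotate before it expels chloride, so the thermodynamically preferred E enol ether (the geometry of the β-methoxyacrylate fungicides) is expected from either isomer of 6, and the α-carbon of 6 carries no hydrogen, so elimination of HCl to an alkynoate cannot compete.

**Step 5**
Reactants: 7 diethyl (2E,2'E)-3,3'-[(4,4',5,5',6,6'-hexamethoxybiphenyl-2,2'-diyl)bis(oxy)]bis[2-(4-methoxyphenyl)acrylate]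
Product: 8 (2E,2'E)-3,3'-[(4,4',5,5',6,6'-hexamethoxybiphenyl-2,2'-diyl)bis(oxy)]bis[2-(4-methoxyphenyl)acrylic acid] (each aryloxy group trans to CO2H)
Conditions: LiOH·H2O (excess), THF/MeOH/H2O, rt; then aq. HCl to pH 2–3
Reagents that add atoms: lithium hydroxide, [Li+].[OH-]
Why: Saponification (acyl substitution by hydroxide) at room temperature, where each carboxylate, once formed, is no longer a Michael acceptor and so shields the aryl enol ether from further attack by hydroxide.

**Step 6**
Reactants: 8 (2E,2'E)-3,3'-[(4,4',5,5',6,6'-hexamethoxybiphenyl-2,2'-diyl)bis(oxy)]bis[2-(4-methoxyphenyl)acrylic acid]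
Product: 10 5,5',6,6',7,7'-hexamethoxy-3,3'-bis(4-methoxyphenyl)-8,8'-bi(4H-chromen-4-one), via the Z-configured diacid 9 (not isolated)
Conditions: P2O5/CH3SO3H (Eaton's reagent, 1:10 w/w), 0.05 M, rt to 45 °C, N2
Reagents that add atoms: none
Why: The P2O5/CH3SO3H medium turns each carboxyl group into a mixed anhydride or an acylium ion, and reversible protonation of the enol ether at the carbon that bears ring B (the future C3) gives an aryloxycarbenium ion whose rotation and deprotonation interconvert the alkene isomers, so the E,E acid 8 is drained through the Z,Z acid 9, the only geometry in which the acyl carbon reaches ring A. The acyl carbon attacks C4a and proton loss restores the arene, which forms C4–C4a; the closest known reaction is the cyclodehydrative intramolecular Friedel–Crafts acylation of 3-aryloxyacrylic acids to chromones, here on a 2-aryl member of that class. Each pyranone ring closes in a 6-exo mode at the acyl carbon (exo-dig for a free acylium ion, exo-trig for the mixed anhydride), the attacking C4a=C8a bond of the arene lying inside the new ring. No stereocenter is formed and the biaryl axis made in step 1 is not touched. The step needs regioselectivity on ring A and geometric convergence of the enol ether: the first is secured because C4a is the only C–H of ring A, ortho to O1 and ortho and para to methoxy groups, while ring B could reach the acyl carbon only through a four-membered ring, and the second by the acid-labile push–pull alkene.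

**Step 7**
Reactants: 10 5,5',6,6',7,7'-hexamethoxy-3,3'-bis(4-methoxyphenyl)-8,8'-bi(4H-chromen-4-one)
Product: 11 5,5',6,6',7,7'-hexahydroxy-3,3'-bis(4-hydroxyphenyl)-8,8'-bi(4H-chromen-4-one) (CNP0254964.0)
Conditions: BBr3 (excess), CH2Cl2, −78 °C to rt; then H2O, work-up under argon
Reagents that add atoms: none
Why: Lewis acid-mediated cleavage of aryl methyl ethers by BBr3 (O–B complexation, then SN2 attack of bromide on methyl), a standard operation on polymethoxyflavonoids that leaves the pyranone rings and the biaryl bond intact at or below room temperature.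

**Compound list**
1 | 3,4,5-trimethoxyphenol | COc1cc(O)cc(OC)c1OC | starting material
2 | 4,4',5,5',6,6'-hexamethoxybiphenyl-2,2'-diol | Oc1cc(OC)c(OC)c(OC)c1-c1c(O)cc(OC)c(OC)c1OC | intermediate
3 | ethyl 4-methoxyphenylacetate | CCOC(=O)Cc1ccc(OC)cc1 | starting material
4 | ethyl formate | CCOC=O | starting material
5 | ethyl 2-(4-methoxyphenyl)-3-oxopropanoate (aldehyde tautomer drawn; mainly enol) | CCOC(=O)C(C=O)c1ccc(OC)cc1 | intermediate
6 | ethyl (E)-3-chloro-2-(4-methoxyphenyl)acrylate | CCOC(=O)/C(=C/Cl)c1ccc(OC)cc1 | intermediate
7 | diethyl (2E,2'E)-3,3'-[(4,4',5,5',6,6'-hexamethoxybiphenyl-2,2'-diyl)bis(oxy)]bis[2-(4-methoxyphenyl)acrylate] | CCOC(=O)/C(=C/Oc1cc(OC)c(OC)c(OC)c1-c1c(O/C=C(/C(=O)OCC)c2ccc(OC)cc2)cc(OC)c(OC)c1OC)c1ccc(OC)cc1 | intermediate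
8 | (2E,2'E)-3,3'-[(4,4',5,5',6,6'-hexamethoxybiphenyl-2,2'-diyl)bis(oxy)]bis[2-(4-methoxyphenyl)acrylic acid] | OC(=O)/C(=C/Oc1cc(OC)c(OC)c(OC)c1-c1c(O/C=C(/C(=O)O)c2ccc(OC)cc2)cc(OC)c(OC)c1OC)c1ccc(OC)cc1 | intermediate
9 | (2Z,2'Z)-3,3'-[(4,4',5,5',6,6'-hexamethoxybiphenyl-2,2'-diyl)bis(oxy)]bis[2-(4-methoxyphenyl)acrylic acid] (aryloxy cis to CO2H; formed in the flask, not isolated) | OC(=O)/C(c1ccc(OC)cc1)=C\Oc1cc(OC)c(OC)c(OC)c1-c1c(O/C=C(\C(=O)O)c2ccc(OC)cc2)cc(OC)c(OC)c1OC | intermediate
10 | 5,5',6,6',7,7'-hexamethoxy-3,3'-bis(4-methoxyphenyl)-8,8'-bi(4H-chromen-4-one) | O=c1c(-c2ccc(OC)cc2)coc2c(-c3c(OC)c(OC)c(OC)c4c(=O)c(-c5ccc(OC)cc5)coc34)c(OC)c(OC)c(OC)c12 | intermediate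
11 | 5,5',6,6',7,7'-hexahydroxy-3,3'-bis(4-hydroxyphenyl)-8,8'-bi(4H-chromen-4-one) | O=c1c(-c2ccc(O)cc2)coc2c(-c3c(O)c(O)c(O)c4c(=O)c(-c5ccc(O)cc5)coc34)c(O)c(O)c(O)c12 | target

**Step count**
Total: 7 steps. Longest linear sequence: 6 steps (steps 2, 3, 4, 5, 6, 7, from ethyl 4-methoxyphenylacetate).

**Steps most likely to fail**

Step 6. The ring closure depends on E-to-Z equilibration of both enol ethers being faster than the side reactions of the protonated enol ether. Those are decarboxylation of the still-free acid, attack of a second electron-rich ring on the aryloxycarbenium carbon, intermolecular acylation to oligomers, and methanesulfonylation of the anisyl rings by the medium. The reaction may also stop after one ring has closed. Fallback, from 2 to 10: 2 would be acylated at the same free carbon, ortho to each hydroxyl, with two equivalents of 4-methoxyphenylacetic acid in BF3·OEt2 at 70–80 °C (Friedel–Crafts deoxybenzoin synthesis). This should give the bis(deoxybenzoin) 1,1'-(2,2'-dihydroxy-4,4',5,5',6,6'-hexamethoxybiphenyl-3,3'-diyl)bis[2-(4-methoxyphenyl)ethanone] F1. Heating F1 with N,N-dimethylformamide dimethyl acetal would then supply C2 through the enaminone and close both pyranone rings at O1–C2, rejoining the route at 10.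

Step 1. The phenoxyl radical may be over-oxidized instead of coupling once: oxidative loss of the para methoxy group to the quinone, further coupling of the biphenol at its remaining ortho carbons, or C–O coupling. Fallback, from 1 to 2: 1 would be protected as 1,2,3-trimethoxy-5-(methoxymethoxy)benzene F2 (MOMCl, i-Pr2NEt, CH2Cl2). Directed ortho-lithiation between OMOM and OMe (n-BuLi, THF, 0 °C) and oxidative homocoupling of the aryllithium with anhydrous CuCl2 should give 4,4',5,5',6,6'-hexamethoxy-2,2'-bis(methoxymethoxy)biphenyl F3. HCl in MeOH removes both acetals from F3 and returns 2.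

Step 5. Hydroxide may add to the oxygen-bearing alkene carbon and expel the biphenolate (the reverse of step 4) faster than it hydrolyses the deactivated push–pull ester, or hydrolysis may stall at the mono-acid. Fallback, from 7 to 10: the diester 7 would not be hydrolysed but cyclized directly in CF3SO3H at 40–60 °C. This is a Friedel–Crafts acylation with the ester as acyl donor, as practised on aryloxy enoate esters in strong acid, with ethanol lost in place of water. No new compound is made (F0), and the route is rejoined at 10.

**Further compounds**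
F1 | step 6 | 1,1'-(2,2'-dihydroxy-4,4',5,5',6,6'-hexamethoxybiphenyl-3,3'-diyl)bis[2-(4-methoxyphenyl)ethanone] | COc1ccc(CC(=O)c2c(O)c(-c3c(O)c(C(=O)Cc4ccc(OC)cc4)c(OC)c(OC)c3OC)c(OC)c(OC)c2OC)cc1
F2 | step 1 | 1,2,3-trimethoxy-5-(methoxymethoxy)benzene | COCOc1cc(OC)c(OC)c(OC)c1
F3 | step 1 | 4,4',5,5',6,6'-hexamethoxy-2,2'-bis(methoxymethoxy)biphenyl | COCOc1cc(OC)c(OC)c(OC)c1-c1c(OCOC)cc(OC)c(OC)c1OC
F0 | step 5 | none | none
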